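Each 14-membered ring carries a syn diol at C3/C4 (cembrane numbering): C3–O is secondary and becomes the lactone oxygen, C4 is a tertiary carbinol bearing a methyl group. That is the retron of a pinacol coupling between a C3 aldehyde and a C4 methyl ketone, so both C3–C4 bonds are cut. One treatment with SmI2 then closes both carbocycles and sets C3, C4, C3′ and C4′. The precursor is a C2-symmetric dimethyl 2,5-dialkyladipate with two epoxy-alkenyl keto-aldehyde arms, built two-directionally from adipoyl chloride by a twofold Ireland–Claisen rearrangement. Methyl esters are used, not tert-butyl esters, so that no acid is needed near the trisubstituted epoxides.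

Key step: step 13

Remark: locants follow cembrane numbering (C1 carries C15, which carries the carboxyl C16 and the linker carbon C17; primes mark the second half); (E)-geranylacetone is taken as the commercial single isomer, and the carbinol centre made in step 1 is racemic because step 12 removes it, so compounds 2–20 (apart from reagents 6, 9, 11 and 17) are epimer mixtures at that carbon, left undefined in the SMILES.

Step 1
Reactants: 1 (E)-geranylacetone
Product: 2 (5E)-6,10-dimethylundeca-5,9-dien-2-ol (racemic)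
Conditions: NaBH4, MeOH, 0 °C
Reagents that add atoms: none
Why: Sodium borohydride reduction of the methyl ketone (carbonyl 1,2-reduction) leaves both trisubstituted alkenes untouched, and the new carbinol centre is left racemic on purpose because step 12 oxidises it back to the C4 ketone.

Step 2
Reactants: 2 (5E)-6,10-dimethylundeca-5,9-dien-2-ol
Product: 3 tert-butyldimethylsilyl ether of 2
Conditions: TBSCl, imidazole, DMF, rt
Reagents that add atoms: tert-butyldimethylsilyl chloride, CC(C)(C)[Si](C)(C)Cl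
Why: Silyl ether formation with TBSCl/imidazole masks the secondary alcohol with a group that survives the oxidants, the Grignard reagent, the metathesis catalyst and the amide base used up to step 8.

Step 3
Reactants: 3 tert-butyldimethylsilyl ether of 2
Product: 4 (2E,6E)-10-[(tert-butyldimethylsilyl)oxy]-2,6-dimethylundeca-2,6-dien-1-ol
Conditions: SeO2 (0.3 equiv), tBuOOH (3 equiv), salicylic acid (0.1 equiv), CH2Cl2, 0 °C → rt
Reagents that add atoms: tert-butyl hydroperoxide, CC(C)(C)OO (oxygen relayed by the SeO2 catalyst)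
Why: Catalytic SeO2 allylic oxidation (ene reaction followed by [2,3]-sigmatropic shift, with tBuOOH as terminal oxidant) attacks the (E)-methyl group of the terminal gem-dimethyl alkene in preference to the more hindered internal alkene and gives the (E)-allylic alcohol that becomes C13–OH.

Step 4
Reactants: 4 (2E,6E)-10-[(tert-butyldimethylsilyl)oxy]-2,6-dimethylundeca-2,6-dien-1-ol
Product: 5 (2S,3S)-epoxy alcohol
Conditions: Ti(OiPr)4 (10 mol %), L-(+)-diethyl tartrate (12 mol %), tBuOOH, 4 Å molecular sieves, CH2Cl2, –20 °C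
Reagents that add atoms: tert-butyl hydroperoxide, CC(C)(C)OO
Why: Katsuki–Sharpless asymmetric epoxidation of the (E)-2-methyl allylic alcohol with the L-(+)-tartrate catalyst delivers oxygen to the alkene face that gives the (2S,3S)-epoxy alcohol, which sets C12 (S) and C11 (S), while the C7=C8 alkene has no allylic hydroxyl to bind titanium and is left alone.

Step 5
Reactants: 5 (2S,3S)-epoxy alcohol; 6 allylmagnesium chloride
Product: 8 (2S,3S)-homoallyl epoxide, via epoxy triflate 7 (not isolated)
Conditions: Tf2O, 2,6-lutidine, CH2Cl2, –78 °C, cold aqueous wash; crude 7 then CH2=CHCH2MgCl, CuI (10 mol %), THF, –78 → –30 °C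
Reagents that add atoms: allylmagnesium chloride, C=CC[Mg]Cl
Why: The primary triflate made at –78 °C is displaced at carbon by the allyl Grignard reagent under copper catalysis (SN2 coupling of an alkyl triflate with a Grignard reagent) faster than the trisubstituted epoxide is opened, which forms C13–C14 and leaves C11 and C12 unchanged.

Step 6
Reactants: 8 (2S,3S)-homoallyl epoxide; 9 (S)-but-3-en-2-ol
Product: 10 (2S,3E)-allylic alcohol
Conditions: second-generation Hoveyda–Grubbs catalyst (5 mol %), 9 (5 equiv), CH2Cl2, 40 °C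
Reagents that add atoms: (S)-but-3-en-2-ol, C[C@H](O)C=C
Why: Olefin cross-metathesis between the terminal alkene and an excess of the less reactive secondary allylic alcohol should give the (E)-disubstituted alkene with loss of ethylene, the trisubstituted alkene and the epoxide being inert to the ruthenium carbene, and the carbinol stereocentre is carried in unchanged from 9.

Step 7
Reactants: 10 (2S,3E)-allylic alcohol (2.1 equiv); 11 adipoyl chloride
Product: 12 bis-allylic adipate
Conditions: pyridine, DMAP (cat.), CH2Cl2, 0 °C → rt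
Reagents that add atoms: adipoyl chloride, O=C(Cl)CCCCC(=O)Cl
Why: Twofold acylation of the secondary allylic alcohol by the diacid chloride under pyridine/DMAP catalysis (nucleophilic acyl substitution) joins the two arms through the C15–C17–C17′–C15′ chain without touching any stereocentre.

Step 8
Reactants: 12 bis-allylic adipate
Product: 15 (15S,1R,15′S,1′R)-diacid diol, via bis(silyl ketene acetal) 13 (not isolated), via bis(silyl ester) 14 (not isolated)
Conditions: 12 added to LiN(iPr)2 (2.5 equiv), THF/DMPU (3:1), –78 °C; TBSCl (3 equiv), –78 → 50 °C; then Bu4NF, THF, rt; aq NaH2PO4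
Reagents that add atoms: none
Why: Twofold Ireland–Claisen rearrangement in which deprotonation in THF/DMPU gives the (Z)-silyl ketene acetals and each [3,3] shift passes through a chair with the carbinol methyl, the C14 chain and C17 all equatorial, so that the (S)-carbinol centre is transferred to C1 (R) and C15 (S) with an (E)-propenyl group on C1, after which fluoride cleaves the silyl esters and both TBS ethers.

Step 9
Reactants: 15 (15S,1R,15′S,1′R)-diacid diol
Product: 16 dimethyl ester of 15
Conditions: Me3SiCHN2, toluene/MeOH (4:1), 0 °C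
Reagents that add atoms: trimethylsilyldiazomethane, C[Si](C)(C)C=[N+]=[N-]
Why: Esterification of the carboxylic acids with trimethylsilyldiazomethane in methanol is neutral and fast, so the epoxides, the secondary alcohols and the C15 centres are not affected.

Step 10
Reactants: 16 dimethyl ester of 15; 17 ethylene
Product: 18 divinyl dimethyl ester
Conditions: second-generation Hoveyda–Grubbs catalyst (10 mol %), ethylene (5 bar), 1,4-benzoquinone (10 mol %), toluene, 40 °C
Reagents that add atoms: ethylene, C=C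
Why: Ethenolysis, that is cross-metathesis with an excess of ethylene, exchanges the ethylidene end of each 1,2-disubstituted propenyl group for a methylene group with loss of propene, while the trisubstituted alkenes do not react and the allylic C1 centres are not touched.

Step 11
Reactants: 18 divinyl dimethyl ester
Product: 20 tetraol dimethyl ester, via tetraboron adduct 19 (not isolated)
Conditions: 9-BBN (6 equiv), THF, 0 °C → rt; then 30% H2O2, pH 7 phosphate buffer, THF/MeOH, 0 °C → rt; used at once in step 12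
Reagents that add atoms: hydrogen peroxide, OO
Why: Hydroboration–oxidation with the bulky 9-BBN places boron on the terminal carbon of the two monosubstituted vinyl groups only, far faster than on the trisubstituted alkenes, and oxidation at pH 7 gives the primary C3 alcohols without base that would lactonise them onto the methyl esters.

Step 12
Reactants: 20 tetraol dimethyl ester
Product: 21 bis(keto-aldehyde) dimethyl ester
Conditions: Dess–Martin periodinane (6 equiv), NaHCO3, CH2Cl2, 0 °C → rt
Reagents that add atoms: none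
Why: Dess–Martin oxidation converts the two primary alcohols into aldehydes and the two secondary alcohols into methyl ketones under buffered conditions that spare epoxides, alkenes and the C1 and C15 centres, and it erases the racemic carbinol centre of step 1.

Step 13
Reactants: 21 bis(keto-aldehyde) dimethyl ester
Product: 22 bis(macrocyclic 3,4-diol) dimethyl ester
Conditions: SmI2 (8 equiv, 0.1 M in THF, no HMPA), 21 added by syringe pump over 10 h (final 1 mM), THF, 0 °C → rt; pH 7 phosphate buffer, 0 °C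
Reagents that add atoms: none
Why: Single-electron transfer from divalent samarium to each aldehyde gives a trivalent-samarium ketyl that adds to the samarium-bound C4 ketone of its own arm, and a second electron with protonation on work-up gives the chelated diolate and then the diol. The closest known reaction is the SmI2 keto-aldehyde pinacol macrocyclisation that closes 14-membered cembranoid rings at C3–C4. Each of the two rings closes in a 14-exo-trig mode, the C3 ketyl carbon attacking the C4 carbonyl carbon whose oxygen stays outside the ring. C3 and C4 (likewise C3′ and C4′) are set relative to each other by the cyclic samarium diolate with C2 and C5 antiperiplanar in the ring, which gives the syn diol; their sense relative to C1 (R) is set by the conformation of the closing chain, in which the C15 branch sits outside the ring and the small C16 methyl ester can bind the oxophilic ketyl samarium in a chair-like array that prefigures the later lactone. The step needs aldehyde–ketone coupling within one arm over coupling of the two aldehydes across the linker (a strained ten-membered ring) and over intermolecular coupling, which slow addition at high dilution and the rigid E-alkene and trans-epoxide of each arm favour, and SmI2 without HMPA leaves the trisubstituted epoxides and methyl esters untouched.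

Step 14
Reactants: 22 bis(macrocyclic 3,4-diol) dimethyl ester
Product: 23 C2-symmetric bis(δ-lactone) diol
Conditions: DBU (0.5 equiv), 4 Å molecular sieves, toluene, rt → 45 °C, stopped at full conversion
Reagents that add atoms: none
Why: Base-catalysed intramolecular transesterification closes each six-membered lactone from the secondary C3 hydroxyl onto the C16 methyl ester with loss of methanol, the tertiary C4 hydroxyl being unable to compete because it would give a seven-membered ring, and the mild amidine base at this temperature should neither open the epoxides nor enolise C15, whose configuration comes from step 8 and is not left to equilibration.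

Step 15
Reactants: 23 C2-symmetric bis(δ-lactone) diol
Product: 24 bis(trimethylsilyl) ether of 23
Conditions: N-(trimethylsilyl)imidazole (6 equiv), CH2Cl2, 40 °C
Reagents that add atoms: N-(trimethylsilyl)imidazole, C[Si](C)(C)n1ccnc1
Why: Silylation with N-(trimethylsilyl)imidazole caps the two hindered tertiary alcohols under neutral conditions so that the base of step 16 is consumed only at carbon.

Step 16
Reactants: 24 bis(trimethylsilyl) ether of 23
Product: 26 CNP0186476.4, via hydroxylated bis(silyl ether) 25 (not isolated)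
Conditions: KN(SiMe3)2 (0.95 equiv) added to 24, THF, –78 → –40 °C; 2-(phenylsulfonyl)-3-phenyloxaziridine (1.3 equiv), –78 °C; AcOH; then Bu4NF/AcOH (1:1), THF, 0 °C; unreacted 24 recycled
Reagents that add atoms: 2-(phenylsulfonyl)-3-phenyloxaziridine, O=S(=O)(c1ccccc1)N1OC1c1ccccc1
Why: Kinetic deprotonation of one of the two equivalent lactones with slightly less than one equivalent of base and oxidation of the potassium enolate by the N-sulfonyloxaziridine (Davis hydroxylation), with oxygen entering the enolate face anti to the C14 substituent on the neighbouring C1, sets C15′ (S), and buffered fluoride then removes the trimethylsilyl ethers.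

Compound list
1 | (E)-geranylacetone, (5E)-6,10-dimethylundeca-5,9-dien-2-one | CC(=O)CC/C=C(C)/CCC=C(C)C | starting material
2 | (5E)-6,10-dimethylundeca-5,9-dien-2-ol (racemic) | CC(O)CC/C=C(C)/CCC=C(C)C | intermediate
3 | tert-butyl{[(5E)-6,10-dimethylundeca-5,9-dien-2-yl]oxy}dimethylsilane (racemic) | CC(CC/C=C(C)/CCC=C(C)C)O[Si](C)(C)C(C)(C)C | intermediate
4 | (2E,6E)-10-[(tert-butyldimethylsilyl)oxy]-2,6-dimethylundeca-2,6-dien-1-ol (10RS) | CC(CC/C=C(C)/CC/C=C(C)/CO)O[Si](C)(C)C(C)(C)C | intermediate
5 | [(2S,3S)-3-{(3E)-7-[(tert-butyldimethylsilyl)oxy]-3-methyloct-3-en-1-yl}-2-methyloxiran-2-yl]methanol (C13–OH, C12 S, C11 S) | OC[C@]1(C)O[C@H]1CC/C(C)=C/CCC(C)O[Si](C)(C)C(C)(C)C | intermediate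
6 | allylmagnesium chloride | C=CC[Mg]Cl | starting material
7 | trifluoromethanesulfonate of 5 (epoxy triflate) | O=S(=O)(OC[C@]1(C)O[C@H]1CC/C(C)=C/CCC(C)O[Si](C)(C)C(C)(C)C)C(F)(F)F | intermediate (not isolated)
8 | (2S,3S)-2-(but-3-en-1-yl)-3-{(3E)-7-[(tert-butyldimethylsilyl)oxy]-3-methyloct-3-en-1-yl}-2-methyloxirane | C=CCC[C@]1(C)O[C@H]1CC/C(C)=C/CCC(C)O[Si](C)(C)C(C)(C)C | intermediate
9 | (S)-but-3-en-2-ol | C[C@H](O)C=C | starting material
10 | (2S,3E)-6-[(2S,3S)-3-{(3E)-7-[(tert-butyldimethylsilyl)oxy]-3-methyloct-3-en-1-yl}-2-methyloxiran-2-yl]hex-3-en-2-ol | C[C@H](O)/C=C/CC[C@]1(C)O[C@H]1CC/C(C)=C/CCC(C)O[Si](C)(C)C(C)(C)C | intermediate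
11 | adipoyl chloride (hexanedioyl dichloride) | O=C(Cl)CCCCC(=O)Cl | starting material
12 | hexanedioate diester of two molecules of 10 (both carbinol carbons S, alkenes E) | O=C(CCCCC(=O)O[C@@H](C)/C=C/CC[C@]1(C)O[C@H]1CC/C(C)=C/CCC(C)O[Si](C)(C)C(C)(C)C)O[C@@H](C)/C=C/CC[C@]1(C)O[C@H]1CC/C(C)=C/CCC(C)O[Si](C)(C)C(C)(C)C | intermediate
13 | bis[(Z)-O-tert-butyldimethylsilyl ketene acetal] of 12 | CC(C)(C)[Si](C)(C)O/C(O[C@@H](C)/C=C/CC[C@]1(C)O[C@H]1CC/C(C)=C/CCC(C)O[Si](C)(C)C(C)(C)C)=C\CC/C=C(\O[Si](C)(C)C(C)(C)C)O[C@@H](C)/C=C/CC[C@]1(C)O[C@H]1CC/C(C)=C/CCC(C)O[Si](C)(C)C(C)(C)C | intermediate (not isolated)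
14 | bis(tert-butyldimethylsilyl) ester of the rearranged diacid, C4 and C4′ oxygens still silylated | C/C=C/[C@@H](CC[C@]1(C)O[C@H]1CC/C(C)=C/CCC(C)O[Si](C)(C)C(C)(C)C)[C@H](CC[C@H](C(=O)O[Si](C)(C)C(C)(C)C)[C@@H](/C=C/C)CC[C@]1(C)O[C@H]1CC/C(C)=C/CCC(C)O[Si](C)(C)C(C)(C)C)C(=O)O[Si](C)(C)C(C)(C)C | intermediate (not isolated)
15 | (2S,5S)-2,5-disubstituted hexanedioic acid; each α-carbon (C15, S) carries a C1 (R) methine bearing an (E)-prop-1-enyl group and the 2-[(2S,3S)-epoxyalkenyl]ethyl arm ending in the free C4 alcohol | C/C=C/[C@@H](CC[C@]1(C)O[C@H]1CC/C(C)=C/CCC(C)O)[C@H](CC[C@H](C(=O)O)[C@@H](/C=C/C)CC[C@]1(C)O[C@H]1CC/C(C)=C/CCC(C)O)C(=O)O | intermediate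
16 | dimethyl ester of 15 | C/C=C/[C@@H](CC[C@]1(C)O[C@H]1CC/C(C)=C/CCC(C)O)[C@H](CC[C@H](C(=O)OC)[C@@H](/C=C/C)CC[C@]1(C)O[C@H]1CC/C(C)=C/CCC(C)O)C(=O)OC | intermediate
17 | ethylene | C=C | starting material
18 | dimethyl (15S,15′S)-adipate with vinyl groups on C1 and C1′ (both R) and free C4, C4′ alcohols | C=C[C@@H](CC[C@]1(C)O[C@H]1CC/C(C)=C/CCC(C)O)[C@H](CC[C@H](C(=O)OC)[C@@H](C=C)CC[C@]1(C)O[C@H]1CC/C(C)=C/CCC(C)O)C(=O)OC | intermediate
19 | 9-BBN adduct of 18: B-alkyl boranes at C3 and C3′, O-borinates at the C4 and C4′ oxygens | C(CB1C2CCCC1CCC2)[C@@H](CC[C@]1(C)O[C@H]1CC/C(C)=C/CCC(C)OB1C2CCCC1CCC2)[C@H](CC[C@H](C(=O)OC)[C@@H](CCB1C2CCCC1CCC2)CC[C@]1(C)O[C@H]1CC/C(C)=C/CCC(C)OB1C2CCCC1CCC2)C(=O)OC | intermediate (not isolated)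
20 | tetraol dimethyl ester: primary C3, C3′ and secondary C4, C4′ alcohols | OCC[C@@H](CC[C@]1(C)O[C@H]1CC/C(C)=C/CCC(C)O)[C@H](CC[C@H](C(=O)OC)[C@@H](CCO)CC[C@]1(C)O[C@H]1CC/C(C)=C/CCC(C)O)C(=O)OC | intermediate
21 | bis(keto-aldehyde) dimethyl ester, key-step precursor: dimethyl (15S,15′S)-adipate whose α-carbons carry C1 (R) methines bearing CH2CHO (C2–C3) and the C14–C4 arm with (11S,12S)-epoxide, (7E)-alkene and C4 methyl ketone | O=CC[C@@H](CC[C@]1(C)O[C@H]1CC/C(C)=C/CCC(C)=O)[C@H](CC[C@H](C(=O)OC)[C@@H](CC=O)CC[C@]1(C)O[C@H]1CC/C(C)=C/CCC(C)=O)C(=O)OC | intermediate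
22 | bis(macrocyclic (3S,4S)-diol) dimethyl ester, key-step product | C/C1=C\CC[C@](C)(O)[C@@H](O)C[C@@H](CC[C@]2(C)O[C@H]2CC1)[C@H](CC[C@H](C(=O)OC)[C@@H]1CC[C@]2(C)O[C@H]2CC/C(C)=C/CC[C@](C)(O)[C@@H](O)C1)C(=O)OC | intermediate
23 | C2-symmetric bis(δ-lactone) with free C4 and C4′ tertiary alcohols (15S,15′S) | C/C1=C\CC[C@](C)(O)[C@@H]2C[C@@H](CC[C@]3(C)O[C@H]3CC1)[C@H](CC[C@@H]1C(=O)O[C@H]3C[C@H]1CC[C@]1(C)O[C@H]1CC/C(C)=C/CC[C@]3(C)O)C(=O)O2 | intermediate
24 | 4,4′-bis(O-trimethylsilyl) ether of 23 | C/C1=C\CC[C@](C)(O[Si](C)(C)C)[C@@H]2C[C@@H](CC[C@]3(C)O[C@H]3CC1)[C@H](CC[C@@H]1C(=O)O[C@H]3C[C@H]1CC[C@]1(C)O[C@H]1CC/C(C)=C/CC[C@]3(C)O[Si](C)(C)C)C(=O)O2 | intermediate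
25 | (15′S)-15′-hydroxy derivative of 24 | C/C1=C\CC[C@](C)(O[Si](C)(C)C)[C@@H]2C[C@@H](CC[C@]3(C)O[C@H]3CC1)[C@H](CC[C@@]1(O)C(=O)O[C@H]3C[C@H]1CC[C@]1(C)O[C@H]1CC/C(C)=C/CC[C@]3(C)O[Si](C)(C)C)C(=O)O2 | intermediate (not isolated)
26 | CNP0186476.4 | C/C1=C\CC[C@](C)(O)[C@@H]2C[C@@H](CC[C@]3(C)O[C@H]3CC1)[C@H](CC[C@@]1(O)C(=O)O[C@H]3C[C@H]1CC[C@]1(C)O[C@H]1CC/C(C)=C/CC[C@]3(C)O)C(=O)O2 | target

Total step count: 16. Longest linear sequence: 16 steps (1 → 26).

Steps most likely to fail

Step 13. What may go wrong: coupling of the two aldehyde ketyls with each other across the linker (ten-membered ring) or between molecules, simple reduction of an aldehyde before it cyclises, and ketyl addition on the wrong face with respect to C1. The fallback sets out from 20 and comes back at 22; it closes the rings one after the other so that only one aldehyde exists at a time. Tetraol 20 is silylated at one primary hydroxyl (Et3SiCl, 1 equiv, imidazole, CH2Cl2, –40 °C, unreacted 20 recycled) to the mono(triethylsilyl) ether F1. Dess–Martin oxidation gives the diketo mono-aldehyde F2, and SmI2 under the conditions of step 13 closes the first ring to the mono-macrocyclic diol F3. Bu4NF/AcOH frees the primary alcohol F4, TEMPO/PhI(OAc)2 oxidises only this primary alcohol to the keto-aldehyde F5, and a second SmI2 cyclisation gives 22.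

Step 8. What may go wrong: incomplete control of the ketene acetal geometry in the polar medium, which erodes C15, and Dieckmann cyclisation of a mono-enolate before the second deprotonation. The fallback sets out from 5 and comes back at 15; it reaches the same C15/C1 relationship from the (E)-ketene acetal, which LiN(iPr)2 forms reliably in THF alone, by inverting the alkene geometry and the carbinol configuration of the allylic ester. Triflate 7, made from 5 as in step 5, is alkylated with 3-lithio-1-(trimethylsilyl)propyne (n-BuLi, TMEDA, –78 °C) to the silyl alkyne F6, and K2CO3/MeOH gives the terminal alkyne F7. n-BuLi and N-methoxy-N-methylacetamide give the ynone F8, and Noyori transfer hydrogenation with RuCl[(R,R)-TsDPEN](p-cymene) in iPrOH gives the (R)-propargylic alcohol F9. Lindlar semi-hydrogenation (H2, Pd/CaCO3 poisoned with Pb(OAc)2, quinoline) gives the (R,Z)-allylic alcohol F10, and adipoyl chloride gives the bis-ester F11. LiN(iPr)2 in THF and TBSCl give the bis[(E)-silyl ketene acetal] F12, whose chair transition state with axial C17 and axial C14 leads to the same bis(silyl ester) 14 and, after Bu4NF, to 15.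

Step 16. What may go wrong: enolisation of both lactones or proton exchange between the enolate and the second lactone (over-oxidation, loss of C15 configuration), and oxygen transfer to the wrong enolate face. The fallback sets out from 22 and comes back at 26; it makes the two halves different before the enolisation, because a δ-lactone is deprotonated much more readily than an open-chain α-branched methyl ester. Lactonisation of 22 as in step 14 is stopped at partial conversion to give the mono-lactone F13 (22 recycled), and N-(trimethylsilyl)imidazole gives the tris(trimethylsilyl) ether F14. KN(SiMe3)2 (1.05 equiv) and the oxaziridine hydroxylate the lactone half only, giving the α-hydroxy lactone F15. Bu4NF/AcOH gives the desilylated hydroxy mono-lactone F16, and DBU in toluene closes the second lactone to 26.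

Further compounds
F1 | step 13 | mono(triethylsilyl) ether of tetraol 20 at one primary (C3′) hydroxyl | OCC[C@@H](CC[C@]1(C)O[C@H]1CC/C(C)=C/CCC(C)O)[C@H](CC[C@H](C(=O)OC)[C@@H](CCO[Si](CC)(CC)CC)CC[C@]1(C)O[C@H]1CC/C(C)=C/CCC(C)O)C(=O)OC
F2 | step 13 | diketo mono-aldehyde with the C3′ triethylsilyl ether | O=CC[C@@H](CC[C@]1(C)O[C@H]1CC/C(C)=C/CCC(C)=O)[C@H](CC[C@H](C(=O)OC)[C@@H](CCO[Si](CC)(CC)CC)CC[C@]1(C)O[C@H]1CC/C(C)=C/CCC(C)=O)C(=O)OC
F3 | step 13 | mono-macrocyclic (3S,4S)-diol, second arm as ketone and C3′ silyl ether | C/C1=C\CC[C@](C)(O)[C@@H](O)C[C@@H](CC[C@]2(C)O[C@H]2CC1)[C@H](CC[C@H](C(=O)OC)[C@@H](CCO[Si](CC)(CC)CC)CC[C@]1(C)O[C@H]1CC/C(C)=C/CCC(C)=O)C(=O)OC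
F4 | step 13 | mono-macrocyclic diol with free primary C3′ alcohol | C/C1=C\CC[C@](C)(O)[C@@H](O)C[C@@H](CC[C@]2(C)O[C@H]2CC1)[C@H](CC[C@H](C(=O)OC)[C@@H](CCO)CC[C@]1(C)O[C@H]1CC/C(C)=C/CCC(C)=O)C(=O)OC
F5 | step 13 | mono-macrocyclic diol with C3′ aldehyde and C4′ ketone | C/C1=C\CC[C@](C)(O)[C@@H](O)C[C@@H](CC[C@]2(C)O[C@H]2CC1)[C@H](CC[C@H](C(=O)OC)[C@@H](CC=O)CC[C@]1(C)O[C@H]1CC/C(C)=C/CCC(C)=O)C(=O)OC
F6 | step 8 | (2S,3S)-epoxide with 4-(trimethylsilyl)but-3-yn-1-yl group on C12 | C[Si](C)(C)C#CCC[C@]1(C)O[C@H]1CC/C(C)=C/CCC(C)O[Si](C)(C)C(C)(C)C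
F7 | step 8 | terminal alkyne from F6 | C#CCC[C@]1(C)O[C@H]1CC/C(C)=C/CCC(C)O[Si](C)(C)C(C)(C)C
F8 | step 8 | methyl ynone | CC(=O)C#CCC[C@]1(C)O[C@H]1CC/C(C)=C/CCC(C)O[Si](C)(C)C(C)(C)C
F9 | step 8 | (R)-propargylic alcohol | C[C@@H](O)C#CCC[C@]1(C)O[C@H]1CC/C(C)=C/CCC(C)O[Si](C)(C)C(C)(C)C
F10 | step 8 | (2R,3Z)-allylic alcohol | C[C@@H](O)/C=C\CC[C@]1(C)O[C@H]1CC/C(C)=C/CCC(C)O[Si](C)(C)C(C)(C)C
F11 | step 8 | hexanedioate diester of two molecules of F10 | O=C(CCCCC(=O)O[C@H](C)/C=C\CC[C@]1(C)O[C@H]1CC/C(C)=C/CCC(C)O[Si](C)(C)C(C)(C)C)O[C@H](C)/C=C\CC[C@]1(C)O[C@H]1CC/C(C)=C/CCC(C)O[Si](C)(C)C(C)(C)C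
F12 | step 8 | bis[(E)-O-tert-butyldimethylsilyl ketene acetal] of F11 | CC(C)(C)[Si](C)(C)O/C(O[C@H](C)/C=C\CC[C@]1(C)O[C@H]1CC/C(C)=C/CCC(C)O[Si](C)(C)C(C)(C)C)=C/CC/C=C(/O[Si](C)(C)C(C)(C)C)O[C@H](C)/C=C\CC[C@]1(C)O[C@H]1CC/C(C)=C/CCC(C)O[Si](C)(C)C(C)(C)C
F13 | step 16 | mono-lactone: one half lactonised, the other half still the (3′S,4′S)-diol methyl ester | C/C1=C\CC[C@](C)(O)[C@@H]2C[C@@H](CC[C@]3(C)O[C@H]3CC1)[C@H](CC[C@H](C(=O)OC)[C@@H]1CC[C@]3(C)O[C@H]3CC/C(C)=C/CC[C@](C)(O)[C@@H](O)C1)C(=O)O2
F14 | step 16 | tris(trimethylsilyl) ether of F13 | C/C1=C\CC[C@](C)(O[Si](C)(C)C)[C@@H]2C[C@@H](CC[C@]3(C)O[C@H]3CC1)[C@H](CC[C@H](C(=O)OC)[C@@H]1CC[C@]3(C)O[C@H]3CC/C(C)=C/CC[C@](C)(O[Si](C)(C)C)[C@@H](O[Si](C)(C)C)C1)C(=O)O2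
F15 | step 16 | α-hydroxy lactone (hydroxylated C15 S) of F14 | C/C1=C\CC[C@](C)(O[Si](C)(C)C)[C@@H]2C[C@@H](CC[C@]3(C)O[C@H]3CC1)[C@@](O)(CC[C@H](C(=O)OC)[C@@H]1CC[C@]3(C)O[C@H]3CC/C(C)=C/CC[C@](C)(O[Si](C)(C)C)[C@@H](O[Si](C)(C)C)C1)C(=O)O2
F16 | step 16 | desilylated hydroxy mono-lactone | C/C1=C\CC[C@](C)(O)[C@@H]2C[C@@H](CC[C@]3(C)O[C@H]3CC1)[C@@](O)(CC[C@H](C(=O)OC)[C@@H]1CC[C@]3(C)O[C@H]3CC/C(C)=C/CC[C@](C)(O)[C@@H](O)C1)C(=O)O2
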